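**Assumptions (one line each)**
- Ethyl 2-(2-bromothiazol-4-yl)acetate (1) and 4-bromopent-4-enoic acid (10) are taken as catalogue building blocks.
- The allenylborane in step 5 is assumed to show the same facial preference as the corresponding Brown allylborane; this is from recollection and should be confirmed by Mosher ester analysis of 9.

**Retrosynthetic overview**
1. The (Z)-diene comes from Z-selective semi-reduction of a conjugated enyne, itself made by Sonogashira coupling of a homopropargylic alcohol with a 2-bromoalkene carbamate (one-step Curtius product).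
2. The carbinol stereocentre comes from asymmetric allenylboration (propargylation) of an α,α-dimethyl aldehyde.
3. The aldehyde comes from a tertiary nitrile (DIBAL), installed at thiazole C2 by Pd-catalysed coupling of the 2-bromothiazole with the zinc reagent of isobutyronitrile.
4. The skipped (Z)-diene at C4 comes from a Z-selective Wittig reaction of a thiazol-4-ylacetaldehyde with a but-3-enyl ylide.
5. No ring is formed: the thiazole is bought as 1.

**Route**

Step 1
Reactants: 1, ethyl 2-(2-bromo-1,3-thiazol-4-yl)acetate
Product: 2, 2-(2-bromo-1,3-thiazol-4-yl)acetaldehyde (used crude)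
Conditions: DIBAL-H (1.1 equiv), CH2Cl2, −78 °C; MeOH quench, aq. Rochelle salt
Reagents that add atoms: none
Why: Partial ester reduction; the tetrahedral aluminium hemiacetal survives at −78 °C and releases the aldehyde on work-up, and the C2–Br bond is inert to DIBAL at this temperature.

Step 2
Reactants: 2; 3, (but-3-en-1-yl)triphenylphosphonium bromide
Product: 4, 2-bromo-4-[(2Z)-hexa-2,5-dien-1-yl]-1,3-thiazole
Conditions: 3 (1.5 equiv), NaHMDS (1.45 equiv), THF, 0 °C; then 2, −78 °C → rt
Reagents that add atoms: 3, C=CCC[P+](c1ccccc1)(c1ccccc1)c1ccccc1.[Br-]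
Why: Wittig olefination with a non-stabilised ylide under lithium-free conditions goes through the kinetic cis-oxaphosphetane and gives the (Z)-alkene; low temperature and no excess base limit enolisation of the aldehyde.

Step 3
Reactants: 4; 5, isobutyronitrile
Product: 6, 2-{4-[(2Z)-hexa-2,5-dien-1-yl]-1,3-thiazol-2-yl}-2-methylpropanenitrile
Conditions: 5, LDA, THF, −78 °C; ZnCl2, → rt; then 4, Pd2(dba)3 (2.5 mol %), P(t-Bu)3 (6 mol %), THF, rt → 45 °C
Reagents that add atoms: 5, CC(C)C#N
Why: Negishi-type α-arylation of a nitrile; the activated 2-bromothiazole C–Br bond adds readily to Pd(0), and the zinc cyanoalkyl is too weakly basic to move the skipped diene into conjugation.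

Step 4
Reactants: 6
Product: 7, 2-{4-[(2Z)-hexa-2,5-dien-1-yl]-1,3-thiazol-2-yl}-2-methylpropanal
Conditions: DIBAL-H (1.3 equiv), toluene, −78 → −20 °C; then aq. Rochelle salt / 10 % tartaric acid, rt
Reagents that add atoms: water, O (carbonyl oxygen, from imine hydrolysis)
Why: DIBAL adds once to the hindered tertiary nitrile to give an N-aluminoimine that hydrolyses to the non-enolisable aldehyde; the alkenes and thiazole are untouched.

Step 5
Reactants: 7; 8, propargyl bromide
Product: 9, (3R)-2-{4-[(2Z)-hexa-2,5-dien-1-yl]-1,3-thiazol-2-yl}-2-methylhex-5-yn-3-ol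
Conditions: 8, Mg, cat. HgCl2, Et2O, 0 °C (allenylMgBr); (+)-Ipc2BOMe [the enantiomer derived from (−)-α-pinene], Et2O, −78 °C → rt; then 7, −100 → −78 °C; ethanolamine work-up
Reagents that add atoms: 8, C#CCBr
Why: Brown-type asymmetric allenylboration; the B-allenyl-diisopinocampheylborane reacts through a cyclic SE2′ transition state to give only the homopropargylic alcohol. The (−)-α-pinene-derived ligands are chosen to deliver carbon to the Re face of the aldehyde, which gives the (R)-carbinol because the quaternary carbon outranks the propargylic CH2.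

Step 6
Reactants: 10, 4-bromopent-4-enoic acid
Product: 11, methyl N-(3-bromobut-3-en-1-yl)carbamate
Conditions: DPPA (1.1 equiv), Et3N, toluene, rt → 85 °C; then MeOH, 70 °C
Reagents that add atoms: diphenylphosphoryl azide, [N-]=[N+]=NP(=O)(Oc1ccccc1)Oc1ccccc1 (supplies N); methanol, CO (supplies OMe)
Why: Curtius rearrangement; the acyl azide loses N2 to give the isocyanate, which methanol traps as the methyl carbamate, and the vinyl bromide is inert.

Step 7
Reactants: 9; 11
Product: 12, methyl N-[(7R)-8-{4-[(2Z)-hexa-2,5-dien-1-yl]-1,3-thiazol-2-yl}-7-hydroxy-8-methyl-3-methylidenenon-4-yn-1-yl]carbamate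
Conditions: 11 (1.5 equiv), Pd(PPh3)4 (5 mol %), CuI (10 mol %), i-Pr2NH, THF (degassed), rt → 40 °C
Reagents that add atoms: 11, C=C(Br)CCNC(=O)OC
Why: Sonogashira coupling of the terminal alkyne with the 2-bromo-1-alkene; the free secondary OH, carbamate N–H, thiazole and skipped diene tolerate the mild amine base, and the stereocentre is not involved.

Step 8
Reactants: 12
Product: 13, mycothiazole, methyl N-[(4Z,7R)-8-{4-[(2Z)-hexa-2,5-dien-1-yl]-1,3-thiazol-2-yl}-7-hydroxy-8-methyl-3-methylidenenon-4-en-1-yl]carbamate
Conditions: Zn(Cu/Ag) [Zn dust, Cu(OAc)2, AgNO3], MeOH/H2O 1:1, 35–40 °C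
Reagents that add atoms: none
Why: Boland semi-reduction; activated zinc reduces only the conjugated (enyne) triple bond by cis delivery of hydrogen, giving the (4Z)-diene and leaving the isolated alkenes and the thiazole alone.

**Compound list**
1 | ethyl 2-(2-bromo-1,3-thiazol-4-yl)acetate | CCOC(=O)Cc1csc(Br)n1 | starting material
2 | 2-(2-bromo-1,3-thiazol-4-yl)acetaldehyde | O=CCc1csc(Br)n1 | intermediate
3 | (but-3-en-1-yl)triphenylphosphonium bromide | C=CCC[P+](c1ccccc1)(c1ccccc1)c1ccccc1.[Br-] | starting material
4 | 2-bromo-4-[(2Z)-hexa-2,5-dien-1-yl]-1,3-thiazole | C=CC/C=C\Cc1csc(Br)n1 | intermediate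
5 | isobutyronitrile | CC(C)C#N | starting material
6 | 2-{4-[(2Z)-hexa-2,5-dien-1-yl]-1,3-thiazol-2-yl}-2-methylpropanenitrile | C=CC/C=C\Cc1csc(C(C)(C)C#N)n1 | intermediate
7 | 2-{4-[(2Z)-hexa-2,5-dien-1-yl]-1,3-thiazol-2-yl}-2-methylpropanal | C=CC/C=C\Cc1csc(C(C)(C)C=O)n1 | intermediate
8 | propargyl bromide | C#CCBr | starting material
9 | (3R)-2-{4-[(2Z)-hexa-2,5-dien-1-yl]-1,3-thiazol-2-yl}-2-methylhex-5-yn-3-ol | C=CC/C=C\Cc1csc(C(C)(C)[C@H](O)CC#C)n1 | intermediate
10 | 4-bromopent-4-enoic acid | C=C(Br)CCC(=O)O | starting material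
11 | methyl N-(3-bromobut-3-en-1-yl)carbamate | C=C(Br)CCNC(=O)OC | intermediate
12 | methyl N-[(7R)-8-{4-[(2Z)-hexa-2,5-dien-1-yl]-1,3-thiazol-2-yl}-7-hydroxy-8-methyl-3-methylidenenon-4-yn-1-yl]carbamate | C=CC/C=C\Cc1csc(C(C)(C)[C@H](O)CC#CC(=C)CCNC(=O)OC)n1 | intermediate
13 | mycothiazole, (R)-carbinol, both disubstituted alkenes Z | C=CC/C=C\Cc1csc(C(C)(C)[C@H](O)C/C=C\C(=C)CCNC(=O)OC)n1 | target

**Totals**
- Total steps: 8
- Longest linear sequence: 7 (steps 1, 2, 3, 4, 5, 7, 8); step 6 is a one-step side branch.

**Three steps most likely to fail, with fallbacks**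
1. Step 2, Wittig on the enolisable thiazolylacetaldehyde (enolisation, self-condensation, Z/E erosion). Fallback: avoid the aldehyde altogether. Build the thiazole by Hantzsch condensation of 2-cyano-2-methylpropanethioamide with 1,3-dichloroacetone, then join the 4-(chloromethyl)thiazole to (Z)-tributyl(penta-1,4-dien-1-yl)stannane by an sp3–sp2 Stille coupling (Pd/CuI/CsF).
2. Step 5, asymmetric allenylboration of the hindered, thiazole-bearing aldehyde (ee, facial sense, allenyl versus propargyl transfer). Fallback: set the stereocentre by resolution of an epoxide. Convert 7 to the terminal epoxide (Corey–Chaykovsky), resolve by Jacobsen hydrolytic kinetic resolution, and open the (S)-epoxide at CH2 with a lithium acetylide/BF3·OEt2.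
3. Step 8, late-stage Zn(Cu/Ag) semi-reduction (incomplete conversion or over-reduction on valuable material). Fallback: form the Z-alkene by cross-coupling instead of reduction. Convert 9 to the 1-iodoalkyne (NIS/AgNO3), reduce with diimide to the (Z)-vinyl iodide, and run a Suzuki or Stille coupling with the 2-boryl or 2-stannyl alkene made by Markovnikov hydrometalation of methyl but-3-yn-1-ylcarbamate.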